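**Plan**

1. Retrosynthesis: C17 is removed (C16=CH2 back to a C16 ketone, carried as a dioxolane) and a ketone is placed on C11. The C12–C13 bond (aldol) and the C8–C9 bond (Michael) are then cut together, which opens rings B and C.
2. Enabling feature: in ring C, C9 and C12 flank C11, and C8 and C13 flank C14. A C11 carbonyl makes C9 and C12 nucleophilic and a ring D enone C8=C14–C13=O makes C8 and C13 electrophilic, so ring C is a [3+3] Michael–aldol adduct and the aryl tether turns the Michael step into the closure of ring B.
3. Forward order: benzofuran (ring A plus furan) from 3-bromo-2-methylphenol; ring D attached as a ketal-protected cyclopentenone (ester-enolate Michael addition, Saegusa–Ito oxidation); rings B and C in one operation; C11 deoxygenation; C16 unmasking and methylenation; hydrolysis.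
4. Stereochemistry: C8 comes from a chiral primary amine–thiourea catalyst in the Michael step and C13 follows from the bridging geometry. C9 and C6 are epimerisable and should settle thermodynamically (ring B cis on ring C; ester pseudo-axial, away from the aryl methyl group).

Key step: step 11

Remark on numbering: gibberellane numbers are used for the core. C6 is CH–CO2H, C8 the quaternary carbon, C9 the benzylic CH, C11 and C12 the ring C methylenes, C13 the carbinol, C14 the one-carbon bridge, C15 and C16 the two-carbon bridge, C17 the methylene carbon; the aryl methyl group is on C4. "Pharbinilate" is the diester of 22 and "17-nor" means that C17 is absent. In these numbers 22 is (6R,8S,9R,13S).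

Assumption: the (1R,2R) catalyst is written in step 11; which catalyst enantiomer gives the required C8 configuration must be settled by experiment, and the (1S,2S) catalyst is taken if the sense is opposite.

**Step 1**
Reactants: 1 3-bromo-2-methylphenol
Product: 2 4-bromo-2-hydroxy-3-methylbenzaldehyde
Conditions: MgCl2, Et3N, (CH2O)n, MeCN, reflux; aq. HCl
Reagents that add atoms: paraformaldehyde (formaldehyde), C=O
Why: Magnesium phenoxide-directed ortho-formylation (Casnati–Skattebøl type) can reach only the single free ortho position of the phenol.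

**Step 2**
Reactants: 2 4-bromo-2-hydroxy-3-methylbenzaldehyde
Product: 3 4-bromo-2-hydroxy-5-iodo-3-methylbenzaldehyde
Conditions: N-iodosuccinimide, CF3CO2H (cat.), MeCN, rt
Reagents that add atoms: N-iodosuccinimide, O=C1CCC(=O)N1I
Why: Electrophilic aromatic iodination should go to the one position that is para to the hydroxyl and meta to the formyl group, and the iodide later tells this carbon apart from the brominated one.

**Step 3**
Reactants: 3 4-bromo-2-hydroxy-5-iodo-3-methylbenzaldehyde
Product: 5 ethyl 6-bromo-5-iodo-7-methyl-1-benzofuran-3-carboxylate, via hemiacetal 4 (not isolated)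
Conditions: N2CHCO2Et, HBF4·OEt2 (10 mol %), CH2Cl2, rt; then conc. H2SO4
Reagents that add atoms: ethyl diazoacetate, CCOC(=O)C=[N+]=[N-]
Why: Acid-catalysed addition of the diazo ester to the aldehyde with 1,2-aryl shift gives an α-aryl-β-oxo ester that closes onto the phenol to hemiacetal 4, which H2SO4 dehydrates (salicylaldehyde/diazoacetate benzofuran annulation).

**Step 4**
Reactants: 5 ethyl 6-bromo-5-iodo-7-methyl-1-benzofuran-3-carboxylate
Product: 6 ethyl 6-bromo-7-methyl-5-(prop-2-en-1-yl)-1-benzofuran-3-carboxylate
Conditions: CH2=CHCH2SnBu3, Pd(PPh3)4 (5 mol %), toluene, 90 °C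
Reagents that add atoms: allyltributylstannane, C=CC[Sn](CCCC)(CCCC)CCCC
Why: Stille coupling, in which zerovalent palladium should insert into the C–I bond much faster than into the flanked C–Br bond, so that only C5 of the benzofuran is allylated.

**Step 5**
Reactants: 6 ethyl 6-bromo-7-methyl-5-(prop-2-en-1-yl)-1-benzofuran-3-carboxylate
Product: 7 ethyl 6-(2-ethoxy-2-oxoethyl)-7-methyl-5-(prop-2-en-1-yl)-1-benzofuran-3-carboxylate
Conditions: BrZnCH2CO2Et (from BrCH2CO2Et and Zn, THF), Pd2(dba)3 (2.5 mol %), XPhos (6 mol %), THF, 65 °C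
Reagents that add atoms: (2-ethoxy-2-oxoethyl)zinc bromide, CCOC(=O)C[Zn]Br (made from ethyl bromoacetate, CCOC(=O)CBr, and Zn)
Why: Negishi-type α-arylation with a Reformatsky reagent is neutral enough for both the ester and the terminal alkene, and a bulky biarylphosphine should allow coupling at the di-ortho-substituted bromide.

**Step 6**
Reactants: 8 cyclopentane-1,2-dione
Product: 9 1,4-dioxaspiro[4.4]nonan-6-one
Conditions: HOCH2CH2OH, TsOH·H2O (cat.), benzene, reflux, Dean–Stark trap
Reagents that add atoms: ethylene glycol, OCCO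
Why: Acid-catalysed monoketalisation with azeotropic removal of water; the remaining carbonyl, now next to the quaternary ketal carbon, should ketalise much more slowly.

**Step 7**
Reactants: 9 1,4-dioxaspiro[4.4]nonan-6-one
Product: 11 1,4-dioxaspiro[4.4]non-7-en-6-one, via silyl enol ether 10 (not isolated)
Conditions: LiN(i-Pr)2, THF, −78 °C; Me3SiCl; then Pd(OAc)2, MeCN, rt
Reagents that add atoms: none
Why: Saegusa–Ito oxidation; the ketone can enolise only towards C7, so the enol ether and hence the enone form regiospecifically.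

**Step 8**
Reactants: 7 ethyl 6-(2-ethoxy-2-oxoethyl)-7-methyl-5-(prop-2-en-1-yl)-1-benzofuran-3-carboxylate; 11 1,4-dioxaspiro[4.4]non-7-en-6-one
Product: 12 ethyl 6-[2-ethoxy-2-oxo-1-(6-oxo-1,4-dioxaspiro[4.4]nonan-8-yl)ethyl]-7-methyl-5-(prop-2-en-1-yl)-1-benzofuran-3-carboxylate
Conditions: LiN(i-Pr)2, THF, −78 °C; then 11, −78 to −30 °C; aq. NH4Cl
Reagents that add atoms: none
Why: Michael addition of the stabilised α-aryl ester enolate to the β-unsubstituted enone, whose carbonyl is shielded by the neighbouring spiro-ketal; both new stereocentres are erased or reset later, so the diastereomer mixture is carried on.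

**Step 9**
Reactants: 12 ethyl 6-[2-ethoxy-2-oxo-1-(6-oxo-1,4-dioxaspiro[4.4]nonan-8-yl)ethyl]-7-methyl-5-(prop-2-en-1-yl)-1-benzofuran-3-carboxylate
Product: 14 ethyl 6-[2-ethoxy-2-oxo-1-(6-oxo-1,4-dioxaspiro[4.4]non-7-en-8-yl)ethyl]-7-methyl-5-(prop-2-en-1-yl)-1-benzofuran-3-carboxylate, via silyl enol ether 13 (not isolated)
Conditions: Me3SiOTf (1.1 equiv), Et3N, CH2Cl2, 0 °C; then Pd(OAc)2, MeCN, rt
Reagents that add atoms: none
Why: Saegusa–Ito oxidation; soft enolisation gives the only possible ketone enol ether, and β-hydride elimination from the ring CH restores the enone with the arylacetate unit on its β-carbon (C8).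

**Step 10**
Reactants: 14 ethyl 6-[2-ethoxy-2-oxo-1-(6-oxo-1,4-dioxaspiro[4.4]non-7-en-8-yl)ethyl]-7-methyl-5-(prop-2-en-1-yl)-1-benzofuran-3-carboxylate
Product: 15 ethyl 6-[2-ethoxy-2-oxo-1-(6-oxo-1,4-dioxaspiro[4.4]non-7-en-8-yl)ethyl]-7-methyl-5-(2-oxopropyl)-1-benzofuran-3-carboxylate
Conditions: PdCl2 (10 mol %), CuCl, O2 (1 atm), DMF/H2O, rt
Reagents that add atoms: water, O
Why: Tsuji–Wacker oxidation of the terminal allyl group gives the methyl ketone (C11) by Markovnikov hydroxypalladation, while the electron-poor trisubstituted enone alkene should not react.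

**Step 11**
Reactants: 15 ethyl 6-[2-ethoxy-2-oxo-1-(6-oxo-1,4-dioxaspiro[4.4]non-7-en-8-yl)ethyl]-7-methyl-5-(2-oxopropyl)-1-benzofuran-3-carboxylate
Product: 17 ketol diethyl 16,16-ethylenedioxy-13-hydroxy-11-oxo-17-norpharbinilate, via spiro diketone 16 (not isolated)
Conditions: 1-[(1R,2R)-2-aminocyclohexyl]-3-[3,5-bis(trifluoromethyl)phenyl]thiourea (20 mol %), PhCO2H (20 mol %), toluene, 40 °C; then NaOEt, EtOH, 50 °C; AcOH quench
Reagents that add atoms: none
Why: Proposed new method: the primary amine of the catalyst condenses with the unhindered methyl ketone to the aryl-conjugated C9 enamine while its thiourea hydrogen-bonds the ring D enone carbonyl, so C9 adds to C8 in a 5-(enolexo)-exo-trig Michael step (ring B) on one enone face to give 16, whose imine tautomerises to the C12 enamine (or, once NaOEt is added, the C12 enolate) and closes ring C by a 6-(enolendo)-exo-trig aldol addition to the ketal-activated C13 carbonyl. The closest known reaction types are primary amine–thiourea-catalysed intramolecular Michael additions of ketones to tethered α,β-unsaturated carbonyl acceptors and base- or amine-mediated Michael–aldol [3+3] annulations of cyclopentenones to 5-hydroxybicyclo[3.2.1]octan-3-ones; not yet shown are the β,β-disubstituted acceptor and the spiro quaternary centre. C8 is set by the catalyst in the Michael step, which should not reverse at 50 °C, and C13 follows from C8 because C12 can reach the carbonyl only across the C14 bridge. C9 (α to the C11 ketone) and C6 (α to the ester) stay epimerisable and are equilibrated by NaOEt: ring B should sit cis on ring C only with H-9 on the side of C15, and this fold should put the C6 ester pseudo-axial, anti to C14 and clear of the C4 methyl group. The step needs C9 and not the methyl carbon to attack (only C9 can close a five-membered ring), an enone that stays electrophilic (the buffered amine/acid medium should leave the acidic C6–H in place, whereas ethoxide alone would first turn the enone into its dienolate), and facial control, which the two-point binding of enamine and enone carbonyl to one catalyst molecule should supply.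

**Step 12**
Reactants: 17 ketol diethyl 16,16-ethylenedioxy-13-hydroxy-11-oxo-17-norpharbinilate
Product: 19 diethyl 16,16-ethylenedioxy-13-hydroxy-17-norpharbinilate, via tosylhydrazone 18 (not isolated)
Conditions: TsNHNH2, AcOH (cat.), EtOH, 60 °C; then catecholborane, CHCl3, 0 °C; NaOAc·3H2O, 60 °C
Reagents that add atoms: none
Why: Caglioti-type reductive deoxygenation: hydride adds to the C=N bond of the tosylhydrazone and acetate-induced loss of sulfinate and N2 leaves the C11 methylene under conditions mild enough for the β-hydroxyl, the ketal and the esters.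

**Step 13**
Reactants: 19 diethyl 16,16-ethylenedioxy-13-hydroxy-17-norpharbinilate
Product: 20 diethyl 13-hydroxy-16-oxo-17-norpharbinilate
Conditions: 2 M HCl, THF, 50 °C
Reagents that add atoms: water, O
Why: Acid hydrolysis of the dioxolane is placed before the alkene is made, because the later allylic tertiary alcohol would rearrange in acid.

**Step 14**
Reactants: 20 diethyl 13-hydroxy-16-oxo-17-norpharbinilate
Product: 21 diethyl pharbinilate
Conditions: Zn, CH2Br2, TiCl4, THF/CH2Cl2, 0 °C to rt
Reagents that add atoms: dibromomethane, BrCBr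
Why: Lombardo methylenation is non-basic, so the α-ketol should neither undergo acyloin rearrangement nor epimerise, and the esters are left alone.

**Step 15**
Reactants: 21 diethyl pharbinilate
Product: 22 pharbinilic acid
Conditions: KOH, EtOH/H2O, 80 °C; then 1 M HCl to pH 3, 0 °C
Reagents that add atoms: potassium hydroxide, [K+].[OH-]
Why: Saponification of both esters; any C6 epimer left should equilibrate through the ester enolate to the same pseudo-axial configuration before it is hydrolysed, and cold, brief acidification avoids acid-induced rearrangement of the allylic tertiary alcohol.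

**Compound list**

1 | 3-bromo-2-methylphenol | Cc1c(O)cccc1Br | starting material
2 | 4-bromo-2-hydroxy-3-methylbenzaldehyde | O=Cc1ccc(Br)c(C)c1O | intermediate
3 | 4-bromo-2-hydroxy-5-iodo-3-methylbenzaldehyde | O=Cc1cc(I)c(Br)c(C)c1O | intermediate
4 | ethyl 6-bromo-2-hydroxy-5-iodo-7-methyl-2,3-dihydro-1-benzofuran-3-carboxylate (hemiacetal, diastereomer mixture, not isolated) | CCOC(=O)C1C(O)Oc2c(C)c(Br)c(I)cc12 | intermediate
5 | ethyl 6-bromo-5-iodo-7-methyl-1-benzofuran-3-carboxylate | CCOC(=O)c1coc2c(C)c(Br)c(I)cc12 | intermediate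
6 | ethyl 6-bromo-7-methyl-5-(prop-2-en-1-yl)-1-benzofuran-3-carboxylate | CCOC(=O)c1coc2c(C)c(Br)c(CC=C)cc12 | intermediate
7 | ethyl 6-(2-ethoxy-2-oxoethyl)-7-methyl-5-(prop-2-en-1-yl)-1-benzofuran-3-carboxylate | CCOC(=O)Cc1c(CC=C)cc2c(C(=O)OCC)coc2c1C | intermediate
8 | cyclopentane-1,2-dione | O=C1CCCC1=O | starting material
9 | 1,4-dioxaspiro[4.4]nonan-6-one | O=C1CCCC12OCCO2 | intermediate
10 | trimethyl(1,4-dioxaspiro[4.4]non-6-en-6-yloxy)silane (not isolated) | C[Si](C)(C)OC1=CCCC12OCCO2 | intermediate
11 | 1,4-dioxaspiro[4.4]non-7-en-6-one | O=C1C=CCC12OCCO2 | intermediate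
12 | ethyl 6-[2-ethoxy-2-oxo-1-(6-oxo-1,4-dioxaspiro[4.4]nonan-8-yl)ethyl]-7-methyl-5-(prop-2-en-1-yl)-1-benzofuran-3-carboxylate (racemic, both diastereomers) | CCOC(=O)C(C1CC(=O)C2(C1)OCCO2)c1c(CC=C)cc2c(C(=O)OCC)coc2c1C | intermediate
13 | trimethylsilyl enol ether of 12 at the ring ketone (not isolated) | CCOC(=O)C(C1C=C(O[Si](C)(C)C)C2(C1)OCCO2)c1c(CC=C)cc2c(C(=O)OCC)coc2c1C | intermediate
14 | ethyl 6-[2-ethoxy-2-oxo-1-(6-oxo-1,4-dioxaspiro[4.4]non-7-en-8-yl)ethyl]-7-methyl-5-(prop-2-en-1-yl)-1-benzofuran-3-carboxylate (racemic, the CH centre is labile) | CCOC(=O)C(C1=CC(=O)C2(C1)OCCO2)c1c(CC=C)cc2c(C(=O)OCC)coc2c1C | intermediate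
15 | ethyl 6-[2-ethoxy-2-oxo-1-(6-oxo-1,4-dioxaspiro[4.4]non-7-en-8-yl)ethyl]-7-methyl-5-(2-oxopropyl)-1-benzofuran-3-carboxylate (racemic, the CH centre is labile) | CCOC(=O)C(C1=CC(=O)C2(C1)OCCO2)c1c(CC(C)=O)cc2c(C(=O)OCC)coc2c1C | intermediate
16 | spiro diketone: ring B closed (C8–C9), ring C open; indane ring B with CO2Et on C6 and acetyl on C9, spiro at C8 to the 2,2-(ethylenedioxy)cyclopentanone ring D; C8 as in 22, C6 and C9 not yet fixed (not isolated) | O1CCOC12C[C@]3(CC2=O)C(C(C)=O)c2cc4c(C(=O)OCC)coc4c(C)c2C3C(=O)OCC | intermediate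
17 | ketol, diethyl 16,16-ethylenedioxy-13-hydroxy-11-oxo-17-norpharbinilate; C6, C8, C9 and C13 arranged as in 22 (C6 ester and H-9 on the side of the C15–C16 bridge) | O1CCOC12C[C@]34C[C@@]2(O)CC(=O)[C@H]3c3cc5c(C(=O)OCC)coc5c(C)c3[C@@H]4C(=O)OCC | intermediate
18 | C11 tosylhydrazone of 17 (not isolated) | O1CCOC12C[C@]34C[C@@]2(O)CC(=NNS(=O)(=O)c5ccc(C)cc5)[C@H]3c3cc6c(C(=O)OCC)coc6c(C)c3[C@@H]4C(=O)OCC | intermediate
19 | diethyl 16,16-ethylenedioxy-13-hydroxy-17-norpharbinilate (C11 methylene; stereocentres arranged as in 22) | O1CCOC12C[C@]34C[C@@]2(O)CC[C@H]3c3cc5c(C(=O)OCC)coc5c(C)c3[C@@H]4C(=O)OCC | intermediate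
20 | diethyl 13-hydroxy-16-oxo-17-norpharbinilate (C16 ketone; stereocentres arranged as in 22) | O=C1C[C@]23C[C@@]1(O)CC[C@H]2c1cc2c(C(=O)OCC)coc2c(C)c1[C@@H]3C(=O)OCC | intermediate
21 | diethyl pharbinilate | C=C1C[C@]23C[C@@]1(O)CC[C@H]2c1cc2c(C(=O)OCC)coc2c(C)c1[C@@H]3C(=O)OCC | intermediate
22 | pharbinilic acid, (6R,8S,9R,13S) in gibberellane numbering | C=C1C[C@]23C[C@@]1(O)CC[C@H]2c1cc2c(C(=O)O)coc2c(C)c1[C@@H]3C(=O)O | target

**Count and risks**

Total step count: 15. Longest linear sequence: 13 steps (steps 1–5 and 8–15); steps 6–7 make the ring D fragment.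

Steps most likely to fail:

Step 11 (proposed new method). The secondary enamine may be too weak a nucleophile for the fully substituted, flanked β-carbon, or it may attack without useful facial discrimination. Fallback, setting out from 15: NaOEt (0.5 equiv) in EtOH at 50 °C should run the same Michael–aldol sequence through enolates, a known base-mediated [3+3] annulation of cyclopentenones. This gives the racemate, that is the spiro diketone 16 together with its mirror image ent-spiro diketone F1 (neither isolated) and then ketol 17 together with its mirror image ent-ketol F2. Preparative chromatography on a chiral stationary phase separates the two, and 17 comes back to the route at step 12.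

Step 5. Oxidative addition and transmetalation at the bromide flanked by the methyl and allyl groups may be slow, letting protodebromination or alkene migration take over. Fallback, setting out from 2 without the iodination: the diazoacetate annulation gives, through ethyl 6-bromo-2-hydroxy-7-methyl-2,3-dihydro-1-benzofuran-3-carboxylate F3 (not isolated), ethyl 6-bromo-7-methyl-1-benzofuran-3-carboxylate F4. Its bromide has only one ortho substituent and should couple readily with BrZnCH2CO2Et to ethyl 6-(2-ethoxy-2-oxoethyl)-7-methyl-1-benzofuran-3-carboxylate F5. Iodination (N-iodosuccinimide, CF3CO2H) at C5, para to the ring oxygen and ortho to the new side chain, should give ethyl 6-(2-ethoxy-2-oxoethyl)-5-iodo-7-methyl-1-benzofuran-3-carboxylate F6, and Stille allylation as in step 4 comes back to the route at 7.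

Step 12. Hydrazone formation at the ketone next to the benzylic methine may stall, or the β-hydroxy ketone may open by retro-aldol cleavage before it is reduced. Fallback, setting out from 17: NaBH4 in EtOH at 0 °C should give the C11 alcohol F7 (either epimer serves). PhOC(S)Cl, pyridine and DMAP should acylate only the secondary hydroxyl to the O-phenyl thionocarbonate F8, and Bu3SnH with AIBN in toluene at 100 °C (Barton–McCombie deoxygenation) should give 19, where the route is rejoined.

**Further compounds**

F1 | step 11 | ent-spiro diketone, mirror image of 16 at C8 (not isolated) | O1CCOC12C[C@@]3(CC2=O)C(C(C)=O)c2cc4c(C(=O)OCC)coc4c(C)c2C3C(=O)OCC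
F2 | step 11 | ent-ketol, mirror image of 17 | O1CCOC12C[C@@]34C[C@]2(O)CC(=O)[C@@H]3c3cc5c(C(=O)OCC)coc5c(C)c3[C@H]4C(=O)OCC
F3 | step 5 | ethyl 6-bromo-2-hydroxy-7-methyl-2,3-dihydro-1-benzofuran-3-carboxylate (hemiacetal, not isolated) | CCOC(=O)C1C(O)Oc2c(C)c(Br)ccc12
F4 | step 5 | ethyl 6-bromo-7-methyl-1-benzofuran-3-carboxylate | CCOC(=O)c1coc2c(C)c(Br)ccc12
F5 | step 5 | ethyl 6-(2-ethoxy-2-oxoethyl)-7-methyl-1-benzofuran-3-carboxylate | CCOC(=O)Cc1ccc2c(C(=O)OCC)coc2c1C
F6 | step 5 | ethyl 6-(2-ethoxy-2-oxoethyl)-5-iodo-7-methyl-1-benzofuran-3-carboxylate | CCOC(=O)Cc1c(I)cc2c(C(=O)OCC)coc2c1C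
F7 | step 12 | C11 alcohol, diethyl 16,16-ethylenedioxy-11,13-dihydroxy-17-norpharbinilate (C11 configuration open, other centres as in 17) | O1CCOC12C[C@]34C[C@@]2(O)CC(O)[C@H]3c3cc5c(C(=O)OCC)coc5c(C)c3[C@@H]4C(=O)OCC
F8 | step 12 | O-phenyl thionocarbonate of F7 at the C11 oxygen | O1CCOC12C[C@]34C[C@@]2(O)CC(OC(=S)Oc5ccccc5)[C@H]3c3cc6c(C(=O)OCC)coc6c(C)c3[C@@H]4C(=O)OCC
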